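The earlier runs and the new flask stem from a simulated flask from invented constants; scatter was added.

A leftover comes first: at 3.00 d the epsilon run shows target and isomer of the product, and 45.5 % of the starting material charged is in neither of them.

- epsilon: starting material 0.020 M; catalyst 0.40 mM; the very flask that is asked about, followed so far
- flask: starting material 0.020 M; catalyst 0.40 mM; time 15 d

- epsilon (time / d: target / %, isomer of the product / %): 0.250: 24.1, 27.9; 0.500: 23.5, 29.9; 1.25: 22.8, 30.3; 3.00: 23.8, 30.7

(each reading ± 0.3 percentage points)



- ratio of target to isomer of the product at 3.0 min
- ratio of target to isomer of the product at 4.0 h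
- ratio of target to isomer of the product at 15 d

The epsilon run is this very flask, so its readings need no scaling. But they stop at 3.00 d, and you are asked about 15 d. So you want a number with no clock in it. Suppose target and isomer of the product pass into each other. Where both amounts stand still, the rate from target to isomer equals the rate back, and time drops out of their quotient. The readings at 1.25 d and 3.00 d give 0.764. Call this reading the standing ratio: target over isomer once both stop moving, which is thermodynamic control if the flat stretch is a balance. I commit to it for 15 d. But the reading at 0.250 d gives 0.864, higher than the standing ratio, and 3.0 min and 4.0 h lie before any reading. So I put both those ratios above it, without a firm figure.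

The forecast gives 1.4, 0.93 and 0.765, and says of the first: “That early value is poorly constrained”.

The flask gives 90.7 at 3.0 min, 1.04 at 4.0 h and 0.769 at 15 d.

    starting material + catalyst ⇌ target + catalyst, rate k1*[starting material]*[catalyst] forward; the back reaction follows from the equilibrium constant (K = 0.510, k = 0.829 M⁻¹ s⁻¹)
    target ⇌ isomer of the product (K = 1.30, k = 1.18 × 10⁻⁴ s⁻¹)
    catalyst ⇌ dormant form (K = 0.463, k = 4.37 × 10⁻⁴ s⁻¹)

The step between target and isomer of the product has the quotient 0.769, with no catalyst written in it, and the flask's 0.769 lies close to the standing ratio. Now take the neighbour flask, charged with 1.0 × 10⁻⁴ M of catalyst, a quarter of the recipe's amount. The standing ratio was read in the epsilon run, at the recipe's catalyst. Carried over unchanged, it gives 0.764 for the neighbour flask at 15 d, and the neighbour flask reads 0.769. At 4.0 h the neighbour flask reads 1.26, higher than the 1.04 of the flask.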